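**Remark on the chemistry.** Ring C of the target has its ether oxygen para and its free hydroxyl meta to the bridge carbon, so the precursor of the key step carries the reacting phenol para and the benzyl ether meta; the macrocycle is 20-membered. The A–B–C phenol keeps this skeleton but is assembled by a copper-mediated etherification and a B-alkyl Suzuki coupling, which avoids an acetal mask, a phosphonium salt and an alkene reduction next to a benzyl ether. Reagents named without a number are taken to be commercial.

## Structural features

Pakyonol is a macrocyclic bis(bibenzyl). Four benzene rings are joined in a 20-membered ring by two diaryl ether oxygens (ring A–O–ring B and ring C–O–ring D) and two ethylene bridges (ring B–CH2CH2–ring C and ring D–CH2CH2–ring A). Ring A is 1,2,4-trisubstituted (methoxy, ortho aryloxy, bridge para to methoxy), ring B is para-disubstituted, ring C carries the ether oxygen para and a free hydroxyl meta to its bridge carbon, and ring D is meta-disubstituted. There is no stereocenter, so the only spatial question is whether the 20-membered ring can close. Fragile points are the oxidisable free phenol of ring C, the benzylic CH2 groups para to oxygen, and, in the intermediates, the electron-rich styrene on ring A. The real difficulties are the macrocyclisation and the ring C–O–ring D ether, in which neither ring has an activating group for fluoride displacement and the oxygen sits next to a second oxygen substituent. The key step uses the 1,3-relationship in ring D between the oxygen-bearing carbon and the bridge-bearing carbon. These map onto C3 and C1 of cyclohexane-1,3-dione: C3 accepts the ring C phenoxide as a vinylogous acyl chloride, and C1 stays a carbonyl for the later carbon–carbon bond before the ring is dehydrogenated to benzene.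

## Logic of the disconnections

20 to 19: the O–CH2Ph bond on ring C is cut. The free phenol is the only oxidation-sensitive group, and a benzyl ether is removed by hydrogenolysis without touching anything else in 19. The demand is that this ether survives base, borane, palladium and quinone oxidant.

19 to 18: two hydrogens are added back to ring D, so the meta-phenylene becomes a 1-alkyl-3-aryloxycyclohexa-1,3-diene. This exposes the latent 1,3-dione pattern. The forward dehydrogenation must be faster than oxidation of the benzylic bridges.

18 to 16 (through 17): the bond between ring D C1 and the neighbouring CH2 of the bridge to ring A is cut, which opens the macrocycle. The acyclic compound 16 carries a vinyl group on ring A and a dienyl triflate on the ring D surrogate. The forward step needs hydroboration of the terminal alkene only, and ring closure under high dilution.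

16 to 14: the O–S bond of the enol triflate is cut to give the ketone. The forward step needs enolisation of the vinylogous ester away from the aryloxy-bearing carbon; the other enolisation regioisomer would converge on 19 all the same.

14 to 11 + 13: the bond between the ring C oxygen and C3 of the six-membered ring is cut. This is the unactivated diaryl ether, and making it on a non-aromatic electrophile replaces a hard aryl C–O coupling by an addition–elimination. The cut separates ring D as a six-carbon block from a three-ring phenol. The demand is O-attack by a single free phenol.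

13 to 12: the C–Cl bond is cut; the chloroenone comes from the dione in one operation.

11 to 10: the vinyl C=C bond is cut to an aldehyde. The aldehyde is the robust carrier of that carbon through coupling and acid steps, and the acid-sensitive styrene appears only after them. The olefination must tolerate a free phenol.

10 to 9: the O–CH2OMe bond is cut. The methoxymethyl ether keeps the ring C 4-oxygen silent during benzylation, olefination and coupling, and must come off without loss of the benzyl ether.

9 to 4 + 7 (through 8): the bond between ring B and the CH2 of the B–C bridge is cut. This gives two fragments of similar size and builds the bridge from a styrene by hydroboration, so no stilbene has to be reduced beside a benzyl ether. The aldehyde of 7 must not meet any boron hydride.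

7 to 5 + 6: the ring B C–O bond of the A–B ether is cut. The forward coupling must take iodide and leave bromide.

4 to 3 to 2 to 1: the vinyl C=C, the O–benzyl and the O–methoxymethyl bonds are cut in turn. The first alkylation must go to the more acidic 4-hydroxyl of 1, para to the formyl group.

## Other disconnections considered

Alternative 1: The cut is the ring A carbon–oxygen bond of the ring A–O–ring B ether, formed as the ring-closing event. The open precursor would be the seco bisphenol A1, with ring A as a 3,5-dibromo-4-hydroxyphenyl unit, ring B as a 3,5-dichloro-4-hydroxyphenyl unit, and both bridges and the ring C–O–ring D ether already in place. Tl(NO3)3 would oxidise A1, the ring B phenol oxygen would bond to a bromine-bearing ortho carbon of ring A, and zinc would reduce the bromodienone to the macrocycle A2.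
- In its favour: ether formation and macrocyclisation coincide, the halogen pattern fixes which ring is donor and which is acceptor, and no catalyst is needed in the closure.
- Against it here: stoichiometric trivalent thallium, three halogens that must be introduced and later removed, and a separate O-methylation of ring A. It also leaves the unactivated ring C–O–ring D ether to a conventional copper coupling.
- Comparison: after ring closure, A2 needs methylation and one hydrogenolysis (halogens and benzyl together), which equals the two operations after ring closure in the chosen plan. Alternative 1 is the better on convergence at the closure. The chosen plan is the better on reagent hazard, on atom economy, and in solving the harder of the two ethers by design.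

Alternative 2: The cut is the ring C C4–O bond, the same ether the chosen plan makes, but formed as the ring closure. In the precursor A3, ring C is a 4-fluoro-3-formylphenyl unit and ring D a free 3-hydroxyphenyl unit. The ring D phenoxide would displace fluoride to give the macrocyclic aldehyde A4, and Dakin-type oxidation with formate hydrolysis would turn the formyl group into the hydroxyl of 20.
- In its favour: fluoride displacement is a well-tried way to close diaryl ether macrocycles and needs no metal. The activating group ends exactly where the hydroxyl is wanted, so ring C needs no protecting group and no final hydrogenolysis. On protecting-group economy this is better than the chosen plan, and as a ring closure it is at least its equal.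
- Against it here: a single ortho formyl group activates only moderately, so the closure would need heat. The peracid oxidation has to work on an ortho-aryloxybenzaldehyde in a molecule with two electron-rich rings. A3 also needs both bridges and the A–B ether, with a free phenol and an aldehyde carried through.
- Comparison: the chosen plan forms the same C–O bond intermolecularly at or near room temperature and closes the ring on a C–C bond instead. Step counts should be similar. Alternative 2 concentrates its risk in the oxidation at the last stage, while the chosen plan concentrates it in the macrocyclising coupling.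

Alternative 3: The cut is again the ring A–O–ring B ether, reached by ring contraction. The 21-membered macrolactone A5 (a ring B benzoate of the ring A phenol) would be treated with Ni(cod)2 and 3,4-bis(dicyclohexylphosphino)thiophene. Zerovalent nickel would insert into the C(acyl)–O bond, CO would be lost, and reductive elimination would give A6, which is identical with 19.
- In its favour: macrolactonisation is among the most dependable ring closures, which is a point where it is better than a macrocyclising cross-coupling. The endgame from A6 is the same single hydrogenolysis as from 19, so the two plans are equal there.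
- Against it here: decarbonylative etherification is best established for electron-poor and heteroaryl carboxylates. An electron-neutral 4-alkylbenzoate of an ortho-methoxyphenol, inside a macrocycle and at the high temperature such reactions need, is at the edge of that chemistry. Nickel with an electron-rich phosphine could also attack the aryl methyl and benzyl ether bonds.
- Comparison: the key bond change is less secure than the addition–elimination of the chosen plan, and the ring C–O–ring D ether still has to be made by other means. Step economy should be comparable.

Key step: step 9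

## Route

Step 1
Reactants: 1 3,4-dihydroxybenzaldehyde
Product: 2 3-hydroxy-4-(methoxymethoxy)benzaldehyde
Conditions: MOMCl (1.05 equiv), K2CO3 (1.1 equiv), acetone, 0 °C → rt
Reagents that add atoms: chloromethyl methyl ether, COCCl
Why: The 4-hydroxyl, para to the formyl group, is the more acidic, so one equivalent of weak base gives mainly its phenoxide and the Williamson alkylation (SN2) takes place there, leaving the 3-hydroxyl free.

Step 2
Reactants: 2 3-hydroxy-4-(methoxymethoxy)benzaldehyde
Product: 3 3-(benzyloxy)-4-(methoxymethoxy)benzaldehyde
Conditions: BnBr (1.2 equiv), K2CO3, DMF, rt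
Reagents that add atoms: benzyl bromide, BrCc1ccccc1
Why: Williamson ether synthesis on the only remaining phenol; the acetal-type methoxymethyl ether is stable to carbonate.

Step 3
Reactants: 3 3-(benzyloxy)-4-(methoxymethoxy)benzaldehyde
Product: 4 2-(benzyloxy)-1-(methoxymethoxy)-4-vinylbenzene
Conditions: Ph3PCH3Br (1.3 equiv), KOtBu (1.25 equiv), THF, 0 °C → rt
Reagents that add atoms: methyltriphenylphosphonium bromide, C[P+](c1ccccc1)(c1ccccc1)c1ccccc1.[Br-]
Why: Wittig methylenation of a non-enolisable aromatic aldehyde; both ethers are inert to the ylide.

Step 4
Reactants: 5 isovanillin (3-hydroxy-4-methoxybenzaldehyde); 6 1-bromo-4-iodobenzene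
Product: 7 3-(4-bromophenoxy)-4-methoxybenzaldehyde
Conditions: 6 (1.5 equiv), CuI (10 mol%), N,N-dimethylglycine hydrochloride (30 mol%), Cs2CO3 (2 equiv), dioxane, 90 °C
Reagents that add atoms: none
Why: Ullmann-type diaryl ether synthesis with an amino acid ligand; the monovalent copper phenoxide reacts with the C–I bond much faster than with C–Br at this temperature, so the bromide is kept for step 5, and excess 6 suppresses a second arylation.

Step 5
Reactants: 4 2-(benzyloxy)-1-(methoxymethoxy)-4-vinylbenzene; 7 3-(4-bromophenoxy)-4-methoxybenzaldehyde
Product: 9 3-{4-[2-(3-benzyloxy-4-(methoxymethoxy)phenyl)ethyl]phenoxy}-4-methoxybenzaldehyde, via ring C alkyl-9-BBN adduct 8 (not isolated)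
Conditions: 4 (1.2 equiv), 9-BBN (1.1 equiv), THF, 0 °C → rt; then 7 (1.0 equiv), Pd(dppf)Cl2 (5 mol%), 3 M aq. K3PO4, DMF, 60 °C
Reagents that add atoms: 9-borabicyclo[3.3.1]nonane (9-BBN), B1C2CCCC1CCC2 (its boryl group is carried only in 8; product 9 keeps one hydrogen from it)
Why: 9-BBN adds anti-Markovnikov to the terminal alkene of 4 to give primary alkylborane 8, and because 4 is in slight excess no B–H is left to reduce the aldehyde of 7. The base-activated borate transmetalates to the arylpalladium bromide formed from 7 and zerovalent palladium, and reductive elimination gives the bibenzyl (B-alkyl Suzuki–Miyaura coupling), the wide-bite-angle dppf ligand disfavouring β-hydride elimination.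

Step 6
Reactants: 9 3-{4-[2-(3-benzyloxy-4-(methoxymethoxy)phenyl)ethyl]phenoxy}-4-methoxybenzaldehyde
Product: 10 3-{4-[2-(3-benzyloxy-4-hydroxyphenyl)ethyl]phenoxy}-4-methoxybenzaldehyde
Conditions: 3 M aq. HCl, THF, 50 °C
Reagents that add atoms: none
Why: Acid-catalysed hydrolysis of the aryl methoxymethyl acetal; the benzyl ether, the diaryl ether and the aldehyde are stable to dilute aqueous acid, and the step is placed before the acid-sensitive styrene exists.

Step 7
Reactants: 10 3-{4-[2-(3-benzyloxy-4-hydroxyphenyl)ethyl]phenoxy}-4-methoxybenzaldehyde
Product: 11 2-(benzyloxy)-4-{2-[4-(2-methoxy-5-vinylphenoxy)phenyl]ethyl}phenol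
Conditions: Ph3PCH3Br (3 equiv), KOtBu (3 equiv), THF, 0 °C → rt; aq. NH4Cl
Reagents that add atoms: methyltriphenylphosphonium bromide, C[P+](c1ccccc1)(c1ccccc1)c1ccccc1.[Br-]
Why: Wittig methylenation; one equivalent of ylide is spent deprotonating the ring C phenol, whose phenoxide is on another ring and not conjugated with the ring A aldehyde, so olefination proceeds normally and the phenol returns on work-up.

Step 8
Reactants: 12 cyclohexane-1,3-dione
Product: 13 3-chlorocyclohex-2-en-1-one
Conditions: (COCl)2 (1.1 equiv), DMF (cat.), CH2Cl2, 0 °C → rt
Reagents that add atoms: oxalyl chloride, O=C(Cl)C(=O)Cl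
Why: The enol of the dione is O-activated and chloride then adds and eliminates at the vinylogous carbon with loss of CO, CO2 and HCl, the standard conversion of a cyclic 1,3-dione into a β-chloroenone.

Step 9
Reactants: 11 2-(benzyloxy)-4-{2-[4-(2-methoxy-5-vinylphenoxy)phenyl]ethyl}phenol; 13 3-chlorocyclohex-2-en-1-one
Product: 14 3-[2-(benzyloxy)-4-{2-[4-(2-methoxy-5-vinylphenoxy)phenyl]ethyl}phenoxy]cyclohex-2-en-1-one
Conditions: 13 (1.2 equiv), K2CO3 (1.5 equiv), DMF, rt → 50 °C
Reagents that add atoms: none
Why: Carbonate converts the ring C phenol of 11 into its phenoxide, which adds to C3 of 13, the β-carbon of the enone, to give a chlorine-bearing enolate; this expels chloride and restores the enone, so the new O–C3 bond joins ring C to the ring D surrogate. The closest known reaction type is the addition–elimination (vinylogous acyl substitution) of phenoxides on 3-halocyclohex-2-enones to give vinylogous aryl esters. No ring is closed and no stereocenter is formed. The selectivity needed is O- over C-attack by the ambident phenoxide, which is secured by the hard, acyl chloride-like electrophile and by a potassium phenoxide in a dipolar aprotic solvent. Only one oxygen can react, because the neighbouring ring C oxygen is benzylated and 11 has a single acidic site. The ortho benzyloxy group costs little, since the electrophilic carbon is unhindered and sp2. The styrene, the benzyl ether and the diaryl ether are inert to carbonate at this temperature. Exchange of the aryloxy group of 14 with further phenoxide would be degenerate and is further limited by the slight excess of 13.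

Step 10
Reactants: 14 3-[2-(benzyloxy)-4-{2-[4-(2-methoxy-5-vinylphenoxy)phenyl]ethyl}phenoxy]cyclohex-2-en-1-one
Product: 16 5-[2-(benzyloxy)-4-{2-[4-(2-methoxy-5-vinylphenoxy)phenyl]ethyl}phenoxy]cyclohexa-1,5-dien-1-yl trifluoromethanesulfonate, via lithium cross-conjugated enolate 15 (not isolated)
Conditions: LiHMDS (1.15 equiv), THF, −78 °C; Comins' reagent (1.2 equiv), −78 → 0 °C; aq. NH4Cl
Reagents that add atoms: N-(5-chloropyridin-2-yl)bis(trifluoromethanesulfonimide) (Comins' reagent), Clc1ccc(nc1)N(S(=O)(=O)C(F)(F)F)S(=O)(=O)C(F)(F)F; lithium bis(trimethylsilyl)amide, [Li]N([Si](C)(C)C)[Si](C)(C)C (its lithium is carried only in 15)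
Why: The hindered amide removes the kinetically accessible proton at C6 of the vinylogous ester, as in Stork–Danheiser chemistry, and cross-conjugated enolate 15 is O-sulfonylated at low temperature. The isomeric dienyl triflate from deprotonation at C4 would converge on 19 after coupling and dehydrogenation, so regiocontrol is not critical.

Step 11
Reactants: 16 5-[2-(benzyloxy)-4-{2-[4-(2-methoxy-5-vinylphenoxy)phenyl]ethyl}phenoxy]cyclohexa-1,5-dien-1-yl trifluoromethanesulfonate
Product: 18 O-benzyl-dihydropakyonol (the 20-membered macrocycle of 19 in which ring D is a cyclohexa-1,3-diene: bridge on C1; aryloxy on C3; C4 and C5 are CH2), via ring A alkyl-9-BBN adduct 17 (not isolated)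
Conditions: 9-BBN (1.2 equiv), THF, 0 °C → rt; then syringe-pump addition over 10 h to Pd(dppf)Cl2 (15 mol%), AsPh3 (15 mol%), Cs2CO3 (3 equiv), DMF/THF/H2O, 50 °C (final 2 mM)
Reagents that add atoms: 9-borabicyclo[3.3.1]nonane (9-BBN), B1C2CCCC1CCC2 (its boryl group is carried only in 17; product 18 keeps one hydrogen from it)
Why: 9-BBN hydroborates the terminal styrene far faster than the trisubstituted, oxygen-substituted ring alkenes and places boron on the terminal carbon. Oxidative addition of zerovalent palladium into the dienyl C–OTf bond, transmetalation of the borate and reductive elimination form the sp3–sp2 bond and close the 20-membered ring (macrocyclising B-alkyl Suzuki–Miyaura coupling), with slow addition keeping the open-chain borane dilute.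

Step 12
Reactants: 18 O-benzyl-dihydropakyonol
Product: 19 O-benzylpakyonol
Conditions: DDQ (1.1 equiv), toluene, 0 °C → rt
Reagents that add atoms: none
Why: Quinone dehydrogenation: hydride abstraction from a ring CH2 of the cyclohexa-1,3-diene gives an oxygen-stabilised cyclohexadienyl cation that loses a proton to form benzene ring D, which should be much faster than oxidation of the bibenzyl CH2 groups or the benzyl ether. The ether oxygen stays on an sp2 carbon throughout, so no phenol is eliminated.

Step 13
Reactants: 19 O-benzylpakyonol
Product: 20 pakyonol
Conditions: H2 (1 atm), 10% Pd/C, EtOAc/EtOH, rt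
Reagents that add atoms: none
Why: Hydrogenolysis of the benzylic C–O bond on palladium; the diaryl ethers, the methyl ether and the saturated bridges are inert.

## Compound list

1 | 3,4-dihydroxybenzaldehyde | O=Cc1ccc(O)c(O)c1 | starting material
2 | 3-hydroxy-4-(methoxymethoxy)benzaldehyde | O=Cc1ccc(OCOC)c(O)c1 | intermediate
3 | 3-(benzyloxy)-4-(methoxymethoxy)benzaldehyde | O=Cc1ccc(OCOC)c(OCc2ccccc2)c1 | intermediate
4 | 2-(benzyloxy)-1-(methoxymethoxy)-4-vinylbenzene | C=Cc1ccc(OCOC)c(OCc2ccccc2)c1 | intermediate
5 | isovanillin (3-hydroxy-4-methoxybenzaldehyde) | COc1ccc(C=O)cc1O | starting material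
6 | 1-bromo-4-iodobenzene | Brc1ccc(I)cc1 | starting material
7 | 3-(4-bromophenoxy)-4-methoxybenzaldehyde | COc1ccc(C=O)cc1Oc1ccc(Br)cc1 | intermediate
8 | 9-{2-[3-benzyloxy-4-(methoxymethoxy)phenyl]ethyl}-9-borabicyclo[3.3.1]nonane (ring C alkyl-9-BBN adduct, not isolated) | COCOc1ccc(CCB2C3CCCC2CCC3)cc1OCc1ccccc1 | intermediate
9 | 3-{4-[2-(3-benzyloxy-4-(methoxymethoxy)phenyl)ethyl]phenoxy}-4-methoxybenzaldehyde | COc1ccc(C=O)cc1Oc1ccc(CCc2ccc(OCOC)c(OCc3ccccc3)c2)cc1 | intermediate
10 | 3-{4-[2-(3-benzyloxy-4-hydroxyphenyl)ethyl]phenoxy}-4-methoxybenzaldehyde | COc1ccc(C=O)cc1Oc1ccc(CCc2ccc(O)c(OCc3ccccc3)c2)cc1 | intermediate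
11 | 2-(benzyloxy)-4-{2-[4-(2-methoxy-5-vinylphenoxy)phenyl]ethyl}phenol (A–B–C phenol with ring A styrene) | COc1ccc(C=C)cc1Oc1ccc(CCc2ccc(O)c(OCc3ccccc3)c2)cc1 | intermediate
12 | cyclohexane-1,3-dione | O=C1CCCC(=O)C1 | starting material
13 | 3-chlorocyclohex-2-en-1-one | O=C1C=C(Cl)CCC1 | intermediate
14 | 3-[2-(benzyloxy)-4-{2-[4-(2-methoxy-5-vinylphenoxy)phenyl]ethyl}phenoxy]cyclohex-2-en-1-one | COc1ccc(C=C)cc1Oc1ccc(CCc2ccc(OC3=CC(=O)CCC3)c(OCc3ccccc3)c2)cc1 | intermediate
15 | lithium cross-conjugated (C1–C6) enolate of 14 (not isolated) | COc1ccc(C=C)cc1Oc1ccc(CCc2ccc(OC3=CC(O[Li])=CCC3)c(OCc3ccccc3)c2)cc1 | intermediate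
16 | 5-[2-(benzyloxy)-4-{2-[4-(2-methoxy-5-vinylphenoxy)phenyl]ethyl}phenoxy]cyclohexa-1,5-dien-1-yl trifluoromethanesulfonate | COc1ccc(C=C)cc1Oc1ccc(CCc2ccc(OC3=CC(OS(=O)(=O)C(F)(F)F)=CCC3)c(OCc3ccccc3)c2)cc1 | intermediate
17 | ring A alkyl-9-BBN adduct of 16 (ring A–CH2CH2–B, not isolated) | COc1ccc(CCB4C5CCCC4CCC5)cc1Oc1ccc(CCc2ccc(OC3=CC(OS(=O)(=O)C(F)(F)F)=CCC3)c(OCc3ccccc3)c2)cc1 | intermediate
18 | O-benzyl-dihydropakyonol (macrocycle with ring D as 1-alkyl-3-aryloxycyclohexa-1,3-diene) | COc1ccc2cc1Oc1ccc(cc1)CCc1ccc(c(OCc3ccccc3)c1)OC1=CC(=CCC1)CC2 | intermediate
19 | O-benzylpakyonol | COc1ccc2cc1Oc1ccc(cc1)CCc1ccc(c(OCc3ccccc3)c1)Oc1cccc(c1)CC2 | intermediate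
20 | pakyonol | COc1ccc2cc1Oc1ccc(cc1)CCc1ccc(c(O)c1)Oc1cccc(c1)CC2 | target

## Step count and risk

Total: 13 steps. Longest linear sequence: 11 steps (steps 1, 2, 3, 5, 6, 7, 9, 10, 11, 12, 13, from 1 to 20). Steps 4 and 8 are one-step side branches.

**Step 11 (macrocyclising B-alkyl Suzuki coupling).** Intermolecular coupling to oligomers can compete with closure of the 20-membered ring. The alkylborane can lose boron by protonolysis or the alkylpalladium can undergo β-hydride elimination. The dienyl triflate can be hydrolysed by the aqueous base during the long addition. Fallback, from 16 to 20: an intramolecular Mizoroki–Heck reaction of the styrene with the dienyl triflate (Pd(OAc)2, P(o-tol)3, Et3N, (n-Bu)4NCl, MeCN, high dilution, 70 °C) would close the ring on a C=C bond and give the macrocyclic triene F1. DDQ would aromatise ring D to the macrocyclic E-stilbene F2. Hydrogenation over Pd/C would saturate the stilbene and cleave the benzyl ether in one operation, rejoining the route at 20 with the same number of steps.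

**Step 10 (kinetic enolate triflation).** The amide base may attack C3 and displace the ring C phenoxide, and the electron-rich dienyl triflate may hydrolyse on isolation. Fallback, from 14 to 19: the enolate would be trapped with TMSCl as the trimethylsilyl dienol ether F3. Saegusa–Ito dehydrogenation with Pd(OAc)2 in MeCN, then tautomerisation, would give the 3-aryloxyphenol F4. Tf2O and pyridine would give the aryl triflate F5. Hydroboration to the alkyl-9-BBN adduct F6 and ring closure under the conditions of step 11 would give 19 directly. Ring D is then aromatic before the macrocyclisation, and the count is unchanged.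

**Step 9 (key step).** C-alkylation at the free ortho position of the phenoxide could compete. A slow reaction of the ortho-substituted phenoxide could let traces of water hydrolyse 13 back to 12. Fallback, from 11 to 19: the surrogate would be given up for a copper-mediated Ullmann coupling of 11 with 1-bromo-3-iodobenzene (CuI, N,N-dimethylglycine hydrochloride, Cs2CO3, dioxane, 90 °C, radical inhibitor), giving the 3-bromophenyl ether F7. Hydroboration to the alkyl-9-BBN adduct F8 and macrocyclising Suzuki coupling onto the aryl bromide would give 19.

**Step 5 (B-alkyl Suzuki coupling beside an aldehyde).** The aldehyde of 7 could be reduced by residual boron hydride or by hydride transfer from the alkylborane, and the alkylborane could be protonated before transmetalation. Fallback, from 4 and 7 to 9: a Mizoroki–Heck reaction (Pd(OAc)2, P(o-tol)3, Et3N, DMF, 100 °C) would give the E-stilbene aldehyde F9. Hydrogenation over Pd/C poisoned with diphenyl sulfide, which spares benzyl ethers and aromatic aldehydes, would give 9.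

**Step 4 (iodide-selective Ullmann etherification).** Iodide/bromide discrimination could erode, leading to double arylation, and the ortho-methoxy phenol could couple sluggishly. Fallback, from 5 to 7: a Chan–Lam oxidative coupling of 5 with 4-bromophenylboronic acid (Cu(OAc)2, pyridine, 4 Å molecular sieves, CH2Cl2, air, rt) would give 7 directly. No oxidative addition to a carbon–halogen bond is involved, so the bromide is not at risk; this fallback makes no new compound (F0).

## Further compounds

F1 | step 11 | macrocyclic triene: ring A and the cyclohexa-1,3-diene ring D joined by an E-CH=CH bridge, benzyl ether retained | COc1ccc(/C=C/C2=CCCC(Oc3ccc(CCc4ccc(O5)cc4)cc3OCc3ccccc3)=C2)cc15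
F2 | step 11 | O-benzyl-dehydropakyonol (macrocyclic E-stilbene between rings A and D) | COc1ccc(/C=C/c2cccc(Oc3ccc(CCc4ccc(O5)cc4)cc3OCc3ccccc3)c2)cc15
F3 | step 10 | trimethylsilyl dienol ether of 14 | COc1ccc(C=C)cc1Oc1ccc(CCc2ccc(OC3=CC(O[Si](C)(C)C)=CCC3)c(OCc3ccccc3)c2)cc1
F4 | step 10 | 3-[2-(benzyloxy)-4-{2-[4-(2-methoxy-5-vinylphenoxy)phenyl]ethyl}phenoxy]phenol | COc1ccc(C=C)cc1Oc1ccc(CCc2ccc(Oc3cccc(O)c3)c(OCc3ccccc3)c2)cc1
F5 | step 10 | aryl triflate of F4 | COc1ccc(C=C)cc1Oc1ccc(CCc2ccc(Oc3cccc(OS(=O)(=O)C(F)(F)F)c3)c(OCc3ccccc3)c2)cc1
F6 | step 10 | ring A alkyl-9-BBN adduct of F5 | COc1ccc(CCB4C5CCCC4CCC5)cc1Oc1ccc(CCc2ccc(Oc3cccc(OS(=O)(=O)C(F)(F)F)c3)c(OCc3ccccc3)c2)cc1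
F7 | step 9 | 2-(benzyloxy)-1-(3-bromophenoxy)-4-{2-[4-(2-methoxy-5-vinylphenoxy)phenyl]ethyl}benzene | COc1ccc(C=C)cc1Oc1ccc(CCc2ccc(Oc3cccc(Br)c3)c(OCc3ccccc3)c2)cc1
F8 | step 9 | ring A alkyl-9-BBN adduct of F7 | COc1ccc(CCB4C5CCCC4CCC5)cc1Oc1ccc(CCc2ccc(Oc3cccc(Br)c3)c(OCc3ccccc3)c2)cc1
F9 | step 5 | 3-{4-[(E)-2-(3-benzyloxy-4-(methoxymethoxy)phenyl)ethenyl]phenoxy}-4-methoxybenzaldehyde | COc1ccc(C=O)cc1Oc1ccc(/C=C/c2ccc(OCOC)c(OCc3ccccc3)c2)cc1
F0 | step 4 | none | none
A1 | alternative 1 | halogenated seco bisphenol (ring A 3,5-dibromo-4-hydroxyphenyl, ring B 3,5-dichloro-4-hydroxyphenyl, ring C benzyl ether) | Oc1c(Br)cc(CCc2cccc(Oc3ccc(CCc4cc(Cl)c(O)c(Cl)c4)cc3OCc3ccccc3)c2)cc1Br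
A2 | alternative 1 | halogenated O-benzyl O-demethyl pakyonol macrocycle | Oc1c(Br)cc2cc1Oc1c(Cl)cc(cc1Cl)CCc1ccc(c(OCc3ccccc3)c1)Oc1cccc(c1)CC2
A3 | alternative 2 | seco phenol with 4-fluoro-3-formylphenyl ring C and 3-hydroxyphenyl ring D | COc1ccc(CCc2cccc(O)c2)cc1Oc1ccc(CCc2ccc(F)c(C=O)c2)cc1
A4 | alternative 2 | macrocyclic aldehyde (pakyonol with CHO in place of OH) | COc1ccc2cc1Oc1ccc(cc1)CCc1ccc(c(C=O)c1)Oc1cccc(c1)CC2
A5 | alternative 3 | 21-membered macrolactone (ring B benzoate of the ring A phenol, ring C benzyl ether) | COc1ccc2cc1OC(=O)c1ccc(cc1)CCc1ccc(c(OCc3ccccc3)c1)Oc1cccc(c1)CC2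
A6 | alternative 3 | O-benzylpakyonol (identical with 19) | COc1ccc2cc1Oc1ccc(cc1)CCc1ccc(c(OCc3ccccc3)c1)Oc1cccc(c1)CC2
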